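**Retrosynthetic overview**

1. Last disconnections: the three MOM ethers, then the C3–C1' bond (Suzuki–Miyaura), giving the ring A/C iodochromone 18 and the ring B chromenyl boronate 10.
2. Ring B and its pyran: 10 ⇐ phenol 8 ⇐ dihydrochromenone 6, with ring B kept as a cyclohexenone and aromatised after the key step. 6 ⇐ redox-active ester 4 + acetylene by a radical [4+2] annulation that forms C3'–C4'' and C3''–C2'' of the pyran in one operation.
3. Enabling feature: ring B has oxygen at C2' and C4' on either side of C3', so it is a masked cyclohexane-1,3-dione. At that oxidation level C3' is the α-carbon of a vinylogous ester and the only sp2 carbon next to C4', the oxygen on C4' (the pyran O) carries the gem-dimethyl carbon C2'' as a tertiary α-oxy radical precursor, and C5' is sp3 and cannot compete.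
4. Ring A/C: 18 ⇐ o-hydroxyacetophenone 16 (enaminone, iodocyclisation) ⇐ 1,3-bis(methoxymethoxy)benzene by two directed metalations (oxetane opening for the C6 side chain, then acetylation) and a carbonyl-directed C–H borylation/oxidation for the ring C oxygen.
5. Ring order: ring B carbocycle (bought as a cyclohexenone) → pyran (step 3) → aromatisation of ring B; ring A (bought) → pyranone ring C (step 10) → union and unmasking.

Key step: step 3

Assumption: the target has no stereocentre, so no stereocontrol is needed; compounds 1, 2, 5, 11 and 12 are taken as catalogue chemicals.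

**Route**

Step 1
Reactants: 1 3-chlorocyclohex-2-en-1-one; 2 2-hydroxy-2-methylpropanoic acid
Product: 3 2-methyl-2-[(3-oxocyclohex-1-en-1-yl)oxy]propanoic acid
Conditions: NaH (2.2 equiv), DMF, 0 °C; then 1, 0 °C → rt; cold 1 M HCl to pH 3
Reagents that add atoms: none
Why: Addition–elimination (vinylogous nucleophilic acyl substitution) of the tertiary alkoxide of the alkoxide–carboxylate dianion at the β-carbon of the β-chloroenone should give the vinylogous ester, the carboxylate being by far the weaker nucleophile.

Step 2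
Reactants: 3 2-methyl-2-[(3-oxocyclohex-1-en-1-yl)oxy]propanoic acid
Product: 4 1,3-dioxoisoindolin-2-yl 2-methyl-2-[(3-oxocyclohex-1-en-1-yl)oxy]propanoate
Conditions: N-hydroxyphthalimide, N,N'-diisopropylcarbodiimide, DMAP (cat.), CH2Cl2, 0 °C → rt
Reagents that add atoms: N-hydroxyphthalimide, O=C1c2ccccc2C(=O)N1O
Why: Steglich-type carbodiimide esterification should convert the hindered acid into its N-acyloxyphthalimide (redox-active ester).

Step 3
Reactants: 4 1,3-dioxoisoindolin-2-yl 2-methyl-2-[(3-oxocyclohex-1-en-1-yl)oxy]propanoate; 5 acetylene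
Product: 6 2,2-dimethyl-7,8-dihydro-2H-chromen-5(6H)-one
Conditions: Ir(ppy)3 (1 mol %; ppy = 2-phenylpyridinato), acetylene (1 atm, balloon), degassed DMSO, blue LEDs (450 nm), rt
Reagents that add atoms: none
Why: Proposed new method: single-electron transfer from photoexcited Ir(ppy)3 to the N-acyloxyphthalimide should release CO2, phthalimide anion and the tertiary α-oxyalkyl radical at the future C2'', which adds to acetylene to make the C3''–C2'' bond and a σ-vinyl radical at C4''; this radical closes onto the enol-ether double bond of the vinylogous ester to make the C4''–C3' bond, and the resulting ring-fused α-oxy radical is oxidised by the tetravalent iridium left from the first electron transfer and loses the proton next to the carbonyl group, so that the cycle is redox-neutral. The closest known reaction types are photoredox decarboxylative additions of redox-active esters to π-acceptors, radical (4+2) annulations of α-aryloxyalkyl radicals with alkenes that give chromans, and photoredox additions of alkyl radicals to acetylene that proceed through vinyl radicals. The pyran ring is closed in a formal [4+2] sense by an intermolecular radical addition followed by a 6-endo-trig radical cyclisation; a competing 5-exo attack at the oxygen-bearing carbon would give a spiro α-keto radical that cannot be oxidised under these conditions and is expected to funnel into the same fused radical by a 1,2-vinyl shift through a cyclopropylcarbinyl radical. No stereocentre is formed, and the cis geometry of the new ring alkene is enforced by the ring. The step needs site selectivity for C3' over C5' and chemoselectivity for acetylene capture over premature oxidation of the first radical: the former is secured by the oxidation level of the substrate, in which C3' is the only sp2 carbon adjacent to the oxygen-bearing carbon while C5' is a saturated CH2, the latter by the acetylene-saturated solution and the low catalyst loading.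

Step 4
Reactants: 6 2,2-dimethyl-7,8-dihydro-2H-chromen-5(6H)-one
Product: 8 2,2-dimethyl-2H-chromen-5-ol, via α-phenylselanyl ketone 7 (not isolated)
Conditions: LiN(iPr)2 (1.1 equiv), THF, −78 °C; PhSeBr, −78 °C; then 30% H2O2, pyridine, CH2Cl2, 0 °C → rt
Reagents that add atoms: none
Why: Kinetic deprotonation of the vinylogous ester at the α'-carbon (C6), selenenylation and selenoxide syn-elimination should give the cross-conjugated cyclohexadienone, which tautomerises to the phenol (α-selenenylation/selenoxide elimination used as a dehydrogenative aromatisation).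

Step 5
Reactants: 8 2,2-dimethyl-2H-chromen-5-ol
Product: 9 5-(methoxymethoxy)-2,2-dimethyl-2H-chromene
Conditions: NaH, DMF, 0 °C; MOMCl, 0 °C → rt
Reagents that add atoms: chloromethyl methyl ether, COCCl
Why: Williamson-type O-alkylation of the sodium phenoxide installs the MOM ether, which serves as directing group in the next step and as protecting group to the end.

Step 6
Reactants: 9 5-(methoxymethoxy)-2,2-dimethyl-2H-chromene
Product: 10 2-[5-(methoxymethoxy)-2,2-dimethyl-2H-chromen-6-yl]-4,4,5,5-tetramethyl-1,3,2-dioxaborolane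
Conditions: n-BuLi, THF, −78 → −10 °C; then 2-isopropoxy-4,4,5,5-tetramethyl-1,3,2-dioxaborolane, −78 °C → rt; H2O
Reagents that add atoms: 2-isopropoxy-4,4,5,5-tetramethyl-1,3,2-dioxaborolane, CC(C)OB1OC(C)(C)C(C)(C)O1
Why: Directed ortho-metalation: the MOM ether should direct lithiation to its only ortho C–H (C6 of the chromene, the future C1'), and trapping with the borate ester gives the pinacol boronate.

Step 7
Reactants: 11 1,3-bis(methoxymethoxy)benzene; 12 2,2-dimethyloxetane
Product: 13 4-[2,6-bis(methoxymethoxy)phenyl]-2-methylbutan-2-ol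
Conditions: n-BuLi, THF, 0 °C; then 12, BF3·OEt2, −78 °C; H2O
Reagents that add atoms: none
Why: Directed ortho-metalation between the two MOM ethers followed by BF3-promoted SN2 opening of the oxetane at its unsubstituted CH2 terminus should install the complete 3-hydroxy-3-methylbutyl chain in one operation.

Step 8
Reactants: 13 4-[2,6-bis(methoxymethoxy)phenyl]-2-methylbutan-2-ol
Product: 14 1-[3-(3-hydroxy-3-methylbutyl)-2,4-bis(methoxymethoxy)phenyl]ethan-1-one
Conditions: s-BuLi (2.2 equiv), TMEDA, THF, −78 °C; then N-methoxy-N-methylacetamide, −78 → 0 °C; H2O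
Reagents that add atoms: N-methoxy-N-methylacetamide, CC(=O)N(C)OC
Why: A second directed ortho-metalation next to a MOM ether (the first equivalent of base is consumed by the tertiary hydroxyl) and acylation with the Weinreb amide, which stops at the ketone stage, should give the aryl methyl ketone.

Step 9
Reactants: 14 1-[3-(3-hydroxy-3-methylbutyl)-2,4-bis(methoxymethoxy)phenyl]ethan-1-one
Product: 16 1-[6-hydroxy-3-(3-hydroxy-3-methylbutyl)-2,4-bis(methoxymethoxy)phenyl]ethan-1-one, via bis(boryl) ketone 15 (not isolated)
Conditions: [Ir(OMe)(cod)]2 (1.5 mol %), AsPh3 (6 mol %), B2pin2, octane, 120 °C; then Me3NO·2H2O, THF, 60 °C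
Reagents that add atoms: trimethylamine N-oxide, C[N+](C)(C)[O-]
Why: Carbonyl-directed iridium-catalysed ortho C–H borylation should functionalise the only C–H next to the acetyl group (the tertiary hydroxyl is borylated as well and freed again), and amine N-oxide oxidation of the C–B bond gives the phenol without the risk of a Dakin-type oxidation.

Step 10
Reactants: 16 1-[6-hydroxy-3-(3-hydroxy-3-methylbutyl)-2,4-bis(methoxymethoxy)phenyl]ethan-1-one
Product: 18 6-(3-hydroxy-3-methylbutyl)-3-iodo-5,7-bis(methoxymethoxy)-4H-chromen-4-one, via enaminone 17 (not isolated)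
Conditions: Me2NCH(OMe)2, toluene, 90 °C; evaporate; then I2, CHCl3, rt
Reagents that add atoms: N,N-dimethylformamide dimethyl acetal, COC(OC)N(C)C; iodine, II
Why: Condensation with the amide acetal gives the enaminone, and iodine-mediated cyclisation (α-iodination, attack of the only free phenol on the iminium carbon, loss of dimethylamine) should give the 3-iodochromone with the side chain unambiguously at C6.

Step 11
Reactants: 18 6-(3-hydroxy-3-methylbutyl)-3-iodo-5,7-bis(methoxymethoxy)-4H-chromen-4-one; 10 2-[5-(methoxymethoxy)-2,2-dimethyl-2H-chromen-6-yl]-4,4,5,5-tetramethyl-1,3,2-dioxaborolane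
Product: 19 6-(3-hydroxy-3-methylbutyl)-5,7-bis(methoxymethoxy)-3-[5-(methoxymethoxy)-2,2-dimethyl-2H-chromen-6-yl]-4H-chromen-4-one
Conditions: PdCl2(dppf) (5 mol %), Na2CO3, DME/H2O, 80 °C
Reagents that add atoms: none
Why: Suzuki–Miyaura cross-coupling of a 3-iodochromone with an arylboronate is the standard construction of the isoflavone C3–C1' bond and should tolerate the free tertiary alcohol and the chromene.

Step 12
Reactants: 19 6-(3-hydroxy-3-methylbutyl)-5,7-bis(methoxymethoxy)-3-[5-(methoxymethoxy)-2,2-dimethyl-2H-chromen-6-yl]-4H-chromen-4-one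
Product: 20 Kanzonol T, 5,7-dihydroxy-6-(3-hydroxy-3-methylbutyl)-3-(5-hydroxy-2,2-dimethyl-2H-chromen-6-yl)-4H-chromen-4-one
Conditions: 3 M aq. HCl (cat.), MeOH/THF, rt → 40 °C
Reagents that add atoms: none
Why: Acid-catalysed acetal exchange with methanol should remove the three MOM ethers under conditions mild enough to leave the tertiary alcohol and the chromene double bond intact.

**Compound list**

1 | 3-chlorocyclohex-2-en-1-one | O=C1C=C(Cl)CCC1 | starting material
2 | 2-hydroxy-2-methylpropanoic acid | CC(C)(O)C(=O)O | starting material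
3 | 2-methyl-2-[(3-oxocyclohex-1-en-1-yl)oxy]propanoic acid | CC(C)(OC1=CC(=O)CCC1)C(=O)O | intermediate
4 | 1,3-dioxoisoindolin-2-yl 2-methyl-2-[(3-oxocyclohex-1-en-1-yl)oxy]propanoate | CC(C)(OC1=CC(=O)CCC1)C(=O)ON1C(=O)c2ccccc2C1=O | intermediate
5 | acetylene | C#C | starting material
6 | 2,2-dimethyl-7,8-dihydro-2H-chromen-5(6H)-one | CC1(C)C=CC2=C(CCCC2=O)O1 | intermediate
7 | 2,2-dimethyl-6-(phenylselanyl)-7,8-dihydro-2H-chromen-5(6H)-one (racemic, not isolated) | CC1(C)C=CC2=C(CCC([Se]c3ccccc3)C2=O)O1 | intermediate
8 | 2,2-dimethyl-2H-chromen-5-ol | CC1(C)C=Cc2c(O)cccc2O1 | intermediate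
9 | 5-(methoxymethoxy)-2,2-dimethyl-2H-chromene | COCOc1cccc2OC(C)(C)C=Cc12 | intermediate
10 | 2-[5-(methoxymethoxy)-2,2-dimethyl-2H-chromen-6-yl]-4,4,5,5-tetramethyl-1,3,2-dioxaborolane | COCOc1c(B2OC(C)(C)C(C)(C)O2)ccc2OC(C)(C)C=Cc12 | intermediate
11 | 1,3-bis(methoxymethoxy)benzene | COCOc1cccc(OCOC)c1 | starting material
12 | 2,2-dimethyloxetane | CC1(C)CCO1 | starting material
13 | 4-[2,6-bis(methoxymethoxy)phenyl]-2-methylbutan-2-ol | CC(C)(O)CCc1c(OCOC)cccc1OCOC | intermediate
14 | 1-[3-(3-hydroxy-3-methylbutyl)-2,4-bis(methoxymethoxy)phenyl]ethan-1-one | CC(=O)c1ccc(OCOC)c(CCC(C)(C)O)c1OCOC | intermediate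
15 | 1-[2,4-bis(methoxymethoxy)-3-{3-methyl-3-[(4,4,5,5-tetramethyl-1,3,2-dioxaborolan-2-yl)oxy]butyl}-6-(4,4,5,5-tetramethyl-1,3,2-dioxaborolan-2-yl)phenyl]ethan-1-one (not isolated) | CC(=O)c1c(B2OC(C)(C)C(C)(C)O2)cc(OCOC)c(CCC(C)(C)OB2OC(C)(C)C(C)(C)O2)c1OCOC | intermediate
16 | 1-[6-hydroxy-3-(3-hydroxy-3-methylbutyl)-2,4-bis(methoxymethoxy)phenyl]ethan-1-one | CC(=O)c1c(O)cc(OCOC)c(CCC(C)(C)O)c1OCOC | intermediate
17 | (E)-3-(dimethylamino)-1-[6-hydroxy-3-(3-hydroxy-3-methylbutyl)-2,4-bis(methoxymethoxy)phenyl]prop-2-en-1-one (not isolated) | CN(C)/C=C/C(=O)c1c(O)cc(OCOC)c(CCC(C)(C)O)c1OCOC | intermediate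
18 | 6-(3-hydroxy-3-methylbutyl)-3-iodo-5,7-bis(methoxymethoxy)-4H-chromen-4-one | CC(C)(O)CCc1c(OCOC)cc2occ(I)c(=O)c2c1OCOC | intermediate
19 | 6-(3-hydroxy-3-methylbutyl)-5,7-bis(methoxymethoxy)-3-[5-(methoxymethoxy)-2,2-dimethyl-2H-chromen-6-yl]-4H-chromen-4-one | CC(C)(O)CCc1c(OCOC)cc2occ(-c3ccc4OC(C)(C)C=Cc4c3OCOC)c(=O)c2c1OCOC | intermediate
20 | Kanzonol T, 5,7-dihydroxy-6-(3-hydroxy-3-methylbutyl)-3-(5-hydroxy-2,2-dimethyl-2H-chromen-6-yl)-4H-chromen-4-one | CC(C)(O)CCc1c(O)cc2occ(-c3ccc4c(c3O)C=CC(C)(C)O4)c(=O)c2c1O | target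

**Summary**

Total step count: 12. Longest linear sequence: 8 steps (steps 1 to 6, then 11 and 12); the ring A/C branch (steps 7 to 10) joins at step 11.

Steps most likely to fail:

Step 3 (proposed new method). The α-oxy radical may add too slowly to acetylene and be oxidised or reduced first, or the vinyl radical may abstract hydrogen before it cyclises. The fallback is pericyclic and known: it sets out from compound 1, which with the sodium alkoxide of 2-methylbut-3-yn-2-ol (NaH, THF) should give 3-[(2-methylbut-3-yn-2-yl)oxy]cyclohex-2-en-1-one F1. Heating F1 (xylene, 140 °C) is expected to trigger a propargyl Claisen rearrangement, 1,5-hydrogen shift and oxa-6π electrocyclisation cascade, which comes back to the route at compound 6.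

Step 9. Catalyst inhibition by the crowded, chelating ketone or competing borylation at the other ring C–H may erode the directed C–H functionalisation. The fallback places the third oxygen before the acetyl group; it sets out from compound 13 and comes back at compound 16. Sterically controlled C–H borylation of 13 ([Ir(OMe)(cod)]2, 4,4'-di-tert-butyl-2,2'-bipyridine, B2pin2) at the only unhindered C–H, para to the side chain, should give 2-methyl-4-[2,6-bis(methoxymethoxy)-4-(4,4,5,5-tetramethyl-1,3,2-dioxaborolan-2-yl)phenyl]butan-2-ol F2. Oxidation (H2O2, NaOH) gives the symmetric 4-(3-hydroxy-3-methylbutyl)-3,5-bis(methoxymethoxy)phenol F3, and ortho-specific formylation (MgCl2, Et3N, paraformaldehyde, MeCN) gives 2-hydroxy-5-(3-hydroxy-3-methylbutyl)-4,6-bis(methoxymethoxy)benzaldehyde F4. Addition of MeMgBr gives racemic 2-(1-hydroxyethyl)-4-(3-hydroxy-3-methylbutyl)-3,5-bis(methoxymethoxy)phenol F5, and MnO2 oxidation of the benzylic alcohol returns compound 16.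

Step 12. Under Brønsted acid the tertiary alcohol may ionise and close onto a neighbouring phenol, or the chromene may hydrate or dimerise. The fallback avoids Brønsted acid by exchanging the protecting groups; it sets out from compound 19 and comes back at compound 20. TESOTf with 2,2'-bipyridyl (CH2Cl2, 0 °C) is expected to convert the three aryl MOM ethers into triethylsilyl ethers and to silylate the tertiary alcohol, giving 5,7-bis[(triethylsilyl)oxy]-3-{2,2-dimethyl-5-[(triethylsilyl)oxy]-2H-chromen-6-yl}-6-{3-methyl-3-[(triethylsilyl)oxy]butyl}-4H-chromen-4-one F6. Fluoride (Bu4NF buffered with AcOH, THF) then releases compound 20.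

**Further compounds**

F1 | step 3 | 3-[(2-methylbut-3-yn-2-yl)oxy]cyclohex-2-en-1-one | CC(C)(C#C)OC1=CC(=O)CCC1
F2 | step 9 | 2-methyl-4-[2,6-bis(methoxymethoxy)-4-(4,4,5,5-tetramethyl-1,3,2-dioxaborolan-2-yl)phenyl]butan-2-ol | CC(C)(O)CCc1c(OCOC)cc(B2OC(C)(C)C(C)(C)O2)cc1OCOC
F3 | step 9 | 4-(3-hydroxy-3-methylbutyl)-3,5-bis(methoxymethoxy)phenol | CC(C)(O)CCc1c(OCOC)cc(O)cc1OCOC
F4 | step 9 | 2-hydroxy-5-(3-hydroxy-3-methylbutyl)-4,6-bis(methoxymethoxy)benzaldehyde | CC(C)(O)CCc1c(OCOC)cc(O)c(C=O)c1OCOC
F5 | step 9 | 2-(1-hydroxyethyl)-4-(3-hydroxy-3-methylbutyl)-3,5-bis(methoxymethoxy)phenol (racemic) | CC(O)c1c(O)cc(OCOC)c(CCC(C)(C)O)c1OCOC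
F6 | step 12 | 5,7-bis[(triethylsilyl)oxy]-3-{2,2-dimethyl-5-[(triethylsilyl)oxy]-2H-chromen-6-yl}-6-{3-methyl-3-[(triethylsilyl)oxy]butyl}-4H-chromen-4-one | CC[Si](CC)(CC)OC(C)(C)CCc1c(O[Si](CC)(CC)CC)cc2occ(-c3ccc4OC(C)(C)C=Cc4c3O[Si](CC)(CC)CC)c(=O)c2c1O[Si](CC)(CC)CC
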